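The plan cuts the cyclopentanone ring of the trans-hydrindane at C2–C3 together with the ethylidene C–CH3 bond (numbered as an indan-2-one: O-acyl C1, ketone C2, ethylidene C3, fusion C3a/C7a, isopropyl C4, enoate C6, methylene C7). The feature exploited is the exocyclic C3 ethylidene whose methyl group points toward C2 (Z): this geometry results when methyl and the C2 aldehyde carbon are delivered to one side of an alkyne attached to C3a. One nickel-catalysed alkylative ynal cyclisation with a methylzinc reagent closes the five-membered ring, forms both bonds and fixes the alkene geometry. Its precursor is a methylenecyclohexane bearing, trans on C7a and C3a, an α-silyloxy acetaldehyde arm and a terminal alkyne.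

Key step: step 10

Remarks and assumptions:
- The cyclohexenone starting material, the protected glycolaldehyde and both carboxylic acids are taken as catalogue compounds.
- Target (indan-2-one) locants are used for every intermediate.
- The primary oxygen is carried as a PMB ether so that it can be removed oxidatively beside an alkene and an alkyne.
- C1 carries the robust TBS ether and C6 the labile TES ether; both stay as silyl ethers through step 10, because esters at these positions would be exposed to zerovalent nickel and the organozinc.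
- The C2 carbinol formed in step 10 is drawn as one epimer; its configuration is irrelevant because step 11 oxidises it.

Step 1
Reactants: 1 (R)-cryptone [(4R)-4-(propan-2-yl)cyclohex-2-en-1-one]; 2 ethynyl(trimethyl)silane
Product: 5 (3aR,4R)-configured trimethylsilyl enol ether (3R,4R)-4-isopropyl-1-(trimethylsilyloxy)-3-[(trimethylsilyl)ethynyl]cyclohex-1-ene, via lithium (trimethylsilyl)acetylide 3 (not isolated), via alkynylzinc bromide 4 (not isolated)
Conditions: 2, n-BuLi, Et2O, −78 °C; ZnBr2, 0 °C; then 1, TMSOTf, −40 °C; Et3N, aq. NaHCO3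
Reagents that add atoms: trimethylsilyl trifluoromethanesulfonate, C[Si](C)(C)OS(=O)(=O)C(F)(F)F
Why: Silyl triflate-promoted conjugate alkynylation of a cyclic enone by an alkynylzinc halide: the alkynyl group should enter at C3a anti to the C4 isopropyl group (3a,4-trans), and O-silylation stores the enolate regiospecifically as the C7=C7a enol silane.

Step 2
Reactants: 5 enol silane; 6 (4-methoxybenzyloxy)acetaldehyde
Product: 10 (1R,3aR,4R,7aR) syn-aldol (2R,3R,4R)-2-[(1R)-1-hydroxy-2-(4-methoxybenzyloxy)ethyl]-4-isopropyl-3-[(trimethylsilyl)ethynyl]cyclohexan-1-one, via lithium enolate 7 (not isolated), via triisopropoxytitanium enolate 8 (not isolated), via titanium aldolate 9 (not isolated)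
Conditions: MeLi, THF, 0 °C; ClTi(OiPr)3, −78 → −40 °C; 6, −78 °C; aq. NH4F
Reagents that add atoms: none
Why: Directed aldol addition of a regiodefined enolate: MeLi unmasks the lithium enolate, transmetalation gives the triisopropoxytitanium enolate, whose additions are syn-selective even for cyclic E-enolates, and the aldehyde should approach C7a anti to the C3a alkynyl group, so that C7a (trans to C3a) and C1 (R, syn adduct) are set together.

Step 3
Reactants: 10 syn-aldol
Product: 11 C1 tert-butyldimethylsilyl ether of 10 (1R,3aR,4R,7aR)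
Conditions: TBSOTf, 2,6-lutidine, CH2Cl2, −78 °C
Reagents that add atoms: tert-butyldimethylsilyl trifluoromethanesulfonate, CC(C)(C)[Si](C)(C)OS(=O)(=O)C(F)(F)F
Why: Silylation of a secondary alcohol with a silyl triflate and a hindered pyridine base, fast at −78 °C and free of retro-aldol or β-elimination; no stereocentre is touched.

Step 4
Reactants: 11 silyloxy ketone
Product: 12 C7-methylidene compound (1R,3aR,4R,7aS) with C1–OTBS, PMB ether and silylated alkyne
Conditions: Zn, CH2Br2, TiCl4 (reagent preformed in THF), CH2Cl2, 0 °C → rt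
Reagents that add atoms: dibromomethane, BrCBr
Why: Takai–Lombardo methylenation, whose non-basic zinc/titanium methylene reagent converts hindered, enolisable ketones into 1,1-disubstituted alkenes without epimerising C7a or eliminating the β-silyloxy group.

Step 5
Reactants: 12 methylidene compound
Product: 13 C6 axial allylic alcohol (1R,3aR,4R,6S,7aS)
Conditions: SeO2 (cat.), t-BuOOH, CH2Cl2, 0 °C → rt
Reagents that add atoms: tert-butyl hydroperoxide, CC(C)(C)OO (terminal oxidant; the oxygen is relayed by selenium dioxide, O=[Se]=O)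
Why: SeO2 allylic hydroxylation (ene reaction, then [2,3]-sigmatropic shift of the allylseleninic acid) of an exocyclic methylene group, which attacks the allylic ring CH2 in preference to the CH and delivers oxygen axially in methylenecyclohexanes, here to C6 trans to the equatorial C7a arm.

Step 6
Reactants: 13 allylic alcohol
Product: 14 terminal alkyne (1R,3aR,4R,6S,7aS) with free C6–OH
Conditions: K2CO3, MeOH, rt
Reagents that add atoms: none
Why: Base-catalysed methanolysis of the alkynyl C–Si bond (protodesilylation), to which the silyl ether, the PMB ether and the free alcohol are inert.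

Step 7
Reactants: 14 alkynyl alcohol
Product: 15 C6 triethylsilyl ether (1R,3aR,4R,6S,7aS)
Conditions: TESOTf, 2,6-lutidine, CH2Cl2, −78 °C
Reagents that add atoms: triethylsilyl trifluoromethanesulfonate, CC[Si](CC)(CC)OS(=O)(=O)C(F)(F)F
Why: Triethylsilylation of the hindered axial allylic alcohol with the silyl triflate; the terminal alkyne C–H is not silylated under these conditions.

Step 8
Reactants: 15 PMB ether
Product: 16 primary alcohol (C2–OH) (1R,3aR,4R,6S,7aS)
Conditions: DDQ, CH2Cl2/pH 7 buffer, 0 °C
Reagents that add atoms: none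
Why: Oxidative PMB ether cleavage by DDQ (hydride abstraction, then hydrolysis of the oxocarbenium ion), buffered so that both silyl ethers survive and leaving the isolated alkene and alkyne untouched.

Step 9
Reactants: 16 primary alcohol
Product: 17 ynal (1R,3aR,4R,6S,7aS): (2R)-2-(tert-butyldimethylsilyloxy)-2-[2-ethynyl-6-methylidene-3-(propan-2-yl)-5-(triethylsilyloxy)cyclohexyl]acetaldehyde
Conditions: Dess–Martin periodinane, NaHCO3, CH2Cl2, 0 °C → rt
Reagents that add atoms: none
Why: Dess–Martin oxidation of the primary alcohol to the α-silyloxy aldehyde under buffered conditions that do not epimerise C1; the aldehyde is used at once.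

Step 10
Reactants: 17 ynal; 18 dimethylzinc
Product: 21 (1R,2R,3Z,3aR,4R,6S,7aS)-1-(tert-butyldimethylsilyloxy)-3-ethylidene-7-methylidene-4-(propan-2-yl)-6-(triethylsilyloxy)octahydro-1H-inden-2-ol, via oxanickelacyclopentene 19 (not isolated), via methylzinc alkoxide 20 (not isolated)
Conditions: Ni(cod)2 (15 mol%), 18 (2.5 equiv), THF, 0 °C, slow addition of 17; aq. NH4Cl
Reagents that add atoms: none
Why: Zerovalent nickel binds the aldehyde and the alkyne of 17 and couples them oxidatively to oxanickelacyclopentene 19, joining C2 to the inner alkyne carbon (C3); transmetalation from ZnMe2 opens the Ni–O bond as the zinc alkoxide, and reductive elimination from the alkenyl(methyl)nickel forms the C–CH3 bond and frees the catalyst. The closest known reaction type is the Ni(cod)2-catalysed alkylative cyclisation of 5-alkynals with organozinc reagents, which is established for terminal alkynes and tolerates silyl ethers. The cyclopentane closes in 5-exo-dig fashion at the alkyne carbon bound to C3a, leaving the former terminal carbon exocyclic, and the trans-diequatorial placement of the two arms on C7a and C3a lets the trans-fused ring form from the chair. The only new stereocentre, C2, is set under substrate control (metallacycle formation anti to the C1 silyloxy group is expected) and is removed in step 11, so either epimer serves. The selectivity that matters is the alkene geometry: nickel and the new C2–C3 bond are cis within the metallacycle and methyl replaces nickel with retention, so methyl must end syn to C2 (Z), while the tether fixes the regiochemistry. Methyl has no β-hydrogen, which excludes the reductive pathway, and slow addition of the ynal at 0 °C should hold back alkyne oligomerisation and direct methyl transfer to the aldehyde.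

Step 11
Reactants: 21 allylic alcohol
Product: 22 (1R,3Z,3aR,4R,6S,7aS)-1-(tert-butyldimethylsilyloxy)-3-ethylidene-7-methylidene-4-(propan-2-yl)-6-(triethylsilyloxy)octahydro-2H-inden-2-one
Conditions: Dess–Martin periodinane, NaHCO3, CH2Cl2, 0 °C → rt
Reagents that add atoms: none
Why: Dess–Martin oxidation of the secondary allylic alcohol to the cross-conjugated enone, which removes the C2 stereocentre and, being neutral and buffered, should not disturb the Z-ethylidene or the C1 centre.

Step 12
Reactants: 22 bis-silyl enone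
Product: 23 C6 alcohol (1R,3Z,3aR,4R,6S,7aS) with C1–OTBS retained
Conditions: PPTS (cat.), MeOH–CH2Cl2, 0 °C
Reagents that add atoms: none
Why: Selective acid-catalysed methanolysis of the triethylsilyl ether, which is cleaved far faster than a tert-butyldimethylsilyl ether.

Step 13
Reactants: 23 C6 alcohol; 24 (E)-3-methylpent-2-enoic acid
Product: 26 C6 (E)-3-methylpent-2-enoate (1R,3Z,3aR,4R,6S,7aS) with C1–OTBS, via O-acylisourea 25 (not isolated)
Conditions: DCC, DMAP (cat.), CH2Cl2, 0 °C → rt
Reagents that add atoms: none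
Why: Steglich esterification (carbodiimide activation, DMAP acyl transfer) of the axial allylic alcohol with retention at C6; without stoichiometric base, dienolisation of the acyl donor should be avoided and its E geometry kept.

Step 14
Reactants: 26 silyl ether
Product: 27 C1 alcohol (α-hydroxy ketone) (1R,3Z,3aR,4R,6S,7aS) bearing the C6 enoate
Conditions: HF·pyridine, pyridine, THF, 0 °C → rt
Reagents that add atoms: none
Why: Fluoride-mediated desilylation with buffered HF·pyridine, which cleaves the Si–O bond without base and so spares the ester, the enone geometry and the enolisable C1 centre.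

Step 15
Reactants: 27 α-hydroxy ketone; 28 (S)-2-methylbutanoic acid
Product: 30 target (1R,3Z,3aR,4R,6S,7aS)-3-ethylidene-7-methylidene-1-{[(2S)-2-methylbutanoyl]oxy}-2-oxo-4-(propan-2-yl)octahydro-1H-inden-6-yl (2E)-3-methylpent-2-enoate, via O-acylisourea 29 (not isolated)
Conditions: DCC, DMAP (cat.), CH2Cl2, 0 °C → rt
Reagents that add atoms: none
Why: Steglich esterification of the α-hydroxy ketone with retention at C1; the mild carbodiimide/DMAP conditions should epimerise neither C1 nor the α-stereocentre of the acid.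

Compound list
1 | (R)-cryptone, (4R)-4-(propan-2-yl)cyclohex-2-en-1-one | CC(C)[C@H]1CCC(=O)C=C1 | starting material
2 | ethynyl(trimethyl)silane | C#C[Si](C)(C)C | starting material
3 | lithium (trimethylsilyl)acetylide | [Li]C#C[Si](C)(C)C | intermediate
4 | bromo[(trimethylsilyl)ethynyl]zinc | Br[Zn]C#C[Si](C)(C)C | intermediate
5 | (3R,4R)-4-isopropyl-1-(trimethylsilyloxy)-3-[(trimethylsilyl)ethynyl]cyclohex-1-ene (alkynyl trans to isopropyl) | C[Si](C)(C)OC1=C[C@H](C#C[Si](C)(C)C)[C@@H](C(C)C)CC1 | intermediate
6 | (4-methoxybenzyloxy)acetaldehyde | O=CCOCc1ccc(OC)cc1 | starting material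
7 | lithium enolate (C7–OLi, C7=C7a) of the 3a,4-trans alkynyl ketone | [Li]OC1=C[C@H](C#C[Si](C)(C)C)[C@@H](C(C)C)CC1 | intermediate
8 | triisopropoxytitanium enolate | CC(C)O[Ti](OC(C)C)(OC(C)C)OC1=C[C@H](C#C[Si](C)(C)C)[C@@H](C(C)C)CC1 | intermediate
9 | triisopropoxytitanium aldolate of 10 | O=C1[C@@H]([C@@H](O[Ti](OC(C)C)(OC(C)C)OC(C)C)COCc2ccc(OC)cc2)[C@H](C#C[Si](C)(C)C)[C@@H](C(C)C)CC1 | intermediate
10 | syn-aldol, (2R,3R,4R)-2-[(1R)-1-hydroxy-2-(4-methoxybenzyloxy)ethyl]-4-isopropyl-3-[(trimethylsilyl)ethynyl]cyclohexan-1-one | O=C1[C@@H]([C@@H](O)COCc2ccc(OC)cc2)[C@H](C#C[Si](C)(C)C)[C@@H](C(C)C)CC1 | intermediate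
11 | C1 tert-butyldimethylsilyl ether of 10 | O=C1[C@@H]([C@@H](O[Si](C)(C)C(C)(C)C)COCc2ccc(OC)cc2)[C@H](C#C[Si](C)(C)C)[C@@H](C(C)C)CC1 | intermediate
12 | C7-methylidene compound (1R,3aR,4R,7aS): C1–OTBS, C2–OPMB, silylated alkyne | C=C1[C@@H]([C@@H](O[Si](C)(C)C(C)(C)C)COCc2ccc(OC)cc2)[C@H](C#C[Si](C)(C)C)[C@@H](C(C)C)CC1 | intermediate
13 | C6 axial allylic alcohol (6S), O trans to the C7a arm and to the isopropyl group | C=C1[C@@H]([C@@H](O[Si](C)(C)C(C)(C)C)COCc2ccc(OC)cc2)[C@H](C#C[Si](C)(C)C)[C@@H](C(C)C)C[C@@H]1O | intermediate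
14 | terminal alkyne with free C6–OH | C=C1[C@@H]([C@@H](O[Si](C)(C)C(C)(C)C)COCc2ccc(OC)cc2)[C@H](C#C)[C@@H](C(C)C)C[C@@H]1O | intermediate
15 | C6 triethylsilyl ether (C1–OTBS, C2–OPMB, terminal alkyne) | C=C1[C@@H]([C@@H](O[Si](C)(C)C(C)(C)C)COCc2ccc(OC)cc2)[C@H](C#C)[C@@H](C(C)C)C[C@@H]1O[Si](CC)(CC)CC | intermediate
16 | primary alcohol (C2–OH) | C=C1[C@@H]([C@@H](O[Si](C)(C)C(C)(C)C)CO)[C@H](C#C)[C@@H](C(C)C)C[C@@H]1O[Si](CC)(CC)CC | intermediate
17 | ynal, (2R)-2-(tert-butyldimethylsilyloxy)-2-[2-ethynyl-6-methylidene-3-(propan-2-yl)-5-(triethylsilyloxy)cyclohexyl]acetaldehyde (1R,3aR,4R,6S,7aS) | C=C1[C@@H]([C@@H](O[Si](C)(C)C(C)(C)C)C=O)[C@H](C#C)[C@@H](C(C)C)C[C@@H]1O[Si](CC)(CC)CC | intermediate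
18 | dimethylzinc | C[Zn]C | starting material
19 | oxanickelacyclopentene (further ligands on nickel omitted) | C=C1[C@@H]2[C@H](C3=C[Ni]O[C@H]3[C@@H]2O[Si](C)(C)C(C)(C)C)[C@@H](C(C)C)C[C@@H]1O[Si](CC)(CC)CC | intermediate
20 | methylzinc alkoxide of 21 | C=C1[C@@H]2[C@H](/C(=C/C)[C@@H](O[Zn]C)[C@@H]2O[Si](C)(C)C(C)(C)C)[C@@H](C(C)C)C[C@@H]1O[Si](CC)(CC)CC | intermediate
21 | (1R,2R,3Z,3aR,4R,6S,7aS)-1-(tert-butyldimethylsilyloxy)-3-ethylidene-7-methylidene-4-(propan-2-yl)-6-(triethylsilyloxy)octahydro-1H-inden-2-ol | C=C1[C@@H]2[C@H](/C(=C/C)[C@@H](O)[C@@H]2O[Si](C)(C)C(C)(C)C)[C@@H](C(C)C)C[C@@H]1O[Si](CC)(CC)CC | intermediate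
22 | (Z)-ethylidene enone, C1–OTBS, C6–OTES | C=C1[C@@H]2[C@H](/C(=C/C)C(=O)[C@@H]2O[Si](C)(C)C(C)(C)C)[C@@H](C(C)C)C[C@@H]1O[Si](CC)(CC)CC | intermediate
23 | C6 alcohol of the enone, C1–OTBS | C=C1[C@@H]2[C@H](/C(=C/C)C(=O)[C@@H]2O[Si](C)(C)C(C)(C)C)[C@@H](C(C)C)C[C@@H]1O | intermediate
24 | (E)-3-methylpent-2-enoic acid | CC/C(C)=C/C(=O)O | starting material
25 | O-acylisourea from 24 and DCC | CC/C(C)=C/C(=O)OC(=NC1CCCCC1)NC1CCCCC1 | intermediate
26 | C6 (E)-3-methylpent-2-enoate, C1–OTBS | C=C1[C@@H]2[C@H](/C(=C/C)C(=O)[C@@H]2O[Si](C)(C)C(C)(C)C)[C@@H](C(C)C)C[C@@H]1OC(=O)/C=C(\C)CC | intermediate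
27 | C1 alcohol (α-hydroxy ketone) with C6 enoate | C=C1[C@@H]2[C@H](/C(=C/C)C(=O)[C@@H]2O)[C@@H](C(C)C)C[C@@H]1OC(=O)/C=C(\C)CC | intermediate
28 | (S)-2-methylbutanoic acid | CC[C@H](C)C(=O)O | starting material
29 | O-acylisourea from 28 and DCC | CC[C@H](C)C(=O)OC(=NC1CCCCC1)NC1CCCCC1 | intermediate
30 | (1R,3Z,3aR,4R,6S,7aS)-3-ethylidene-7-methylidene-1-{[(2S)-2-methylbutanoyl]oxy}-2-oxo-4-(propan-2-yl)octahydro-1H-inden-6-yl (2E)-3-methylpent-2-enoate | C=C1[C@@H]2[C@H](/C(=C/C)C(=O)[C@@H]2OC(=O)[C@@H](C)CC)[C@@H](C(C)C)C[C@@H]1OC(=O)/C=C(\C)CC | target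

Total step count: 15. Longest linear sequence: 15 steps (1 → 30).

Steps most likely to fail

1. Step 10. Methyl transfer from zinc to the aldehyde, or nickel-mediated oligomerisation of the terminal alkyne, may outrun the oxidative cyclisation, and closure of the trans-fused ring may be slow. The fallback gives up the one-pot three-component event and forms the same C2–C3 bond from a preformed alkenyl triflate of defined geometry by chromium-mediated addition. It sets out from 15. Gold-catalysed Markovnikov hydration of the alkyne (Ph3PAuNTf2 cat., aqueous dioxane) should give the methyl ketone F1. Kinetic enolisation at the methyl group (LDA, THF, −78 °C) and MeI should give the ethyl ketone F2. KHMDS and PhNTf2 should convert its Z-configured enolate into the (Z)-enol triflate F3, with triflate and methyl cis; the geometry is checked and any E isomer removed at this stage. DDQ and then Dess–Martin periodinane, as in steps 8 and 9, should give the primary alcohol F4 and the aldehyde F5. Intramolecular Nozaki–Hiyama–Kishi coupling (CrCl2, NiCl2 cat., DMF) then forms C2–C3 with retention of the alkene geometry and comes back to the route at 21 (either C2 epimer).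

2. Step 2. The aldehyde may add with poor simple diastereoselection through the competing chair transition state, giving the anti adduct with the wrong C1 configuration. The fallback sets C1 by inversion after the aldol instead of in it. It sets out from 5. The lithium enolate alone (MeLi, THF; then 6, −78 °C) should favour, through a closed chair transition state, the anti aldol F6; this is also the by-product of step 2. Takai–Lombardo methylenation of the unprotected hydroxy ketone should give the homoallylic alcohol F7. A Mitsunobu reaction (4-nitrobenzoic acid, PPh3, DIAD, THF) inverts C1 and should give the 4-nitrobenzoate F8. DIBAL (CH2Cl2, −78 °C) should release the alcohol F9 with the required C1 configuration. TBSOTf/2,6-lutidine then comes back to the route at 12.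

3. Step 5. Hydrogen abstraction may occur at the C7a methine instead of C6, or the allylic alcohol may be oxidised further to the enone. The fallback brings in the C6 oxygen at the ketone stage by enolate chemistry. It sets out from 11. Kinetic deprotonation at C6 (LiHMDS, TMSCl, THF, −78 °C) should give the enol silane F10. Rubottom oxidation (mCPBA, NaHCO3, CH2Cl2, 0 °C; then citric acid, MeOH), with the peracid approaching anti to the C7a arm, should give the α-hydroxy ketone F11 with the C6 oxygen trans to that arm. Non-basic Takai–Lombardo methylenation of F11 then comes back to the route at 13.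

Further compounds
F1 | step 10 | methyl ketone (acetyl on C3a; C1–OTBS, C2–OPMB, C6–OTES) | C=C1[C@@H]([C@@H](O[Si](C)(C)C(C)(C)C)COCc2ccc(OC)cc2)[C@H](C(C)=O)[C@@H](C(C)C)C[C@@H]1O[Si](CC)(CC)CC
F2 | step 10 | ethyl ketone (propanoyl on C3a) | C=C1[C@@H]([C@@H](O[Si](C)(C)C(C)(C)C)COCc2ccc(OC)cc2)[C@H](C(=O)CC)[C@@H](C(C)C)C[C@@H]1O[Si](CC)(CC)CC
F3 | step 10 | (Z)-enol triflate (triflate and methyl cis) | C=C1[C@@H]([C@@H](O[Si](C)(C)C(C)(C)C)COCc2ccc(OC)cc2)[C@H](/C(=C/C)OS(=O)(=O)C(F)(F)F)[C@@H](C(C)C)C[C@@H]1O[Si](CC)(CC)CC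
F4 | step 10 | primary alcohol of the enol triflate | C=C1[C@@H]([C@@H](O[Si](C)(C)C(C)(C)C)CO)[C@H](/C(=C/C)OS(=O)(=O)C(F)(F)F)[C@@H](C(C)C)C[C@@H]1O[Si](CC)(CC)CC
F5 | step 10 | α-silyloxy aldehyde of the enol triflate | C=C1[C@@H]([C@@H](O[Si](C)(C)C(C)(C)C)C=O)[C@H](/C(=C/C)OS(=O)(=O)C(F)(F)F)[C@@H](C(C)C)C[C@@H]1O[Si](CC)(CC)CC
F6 | step 2 | anti aldol (C1 epimer of 10) | O=C1[C@@H]([C@H](O)COCc2ccc(OC)cc2)[C@H](C#C[Si](C)(C)C)[C@@H](C(C)C)CC1
F7 | step 2 | C7-methylidene homoallylic alcohol (C1 epimer) | C=C1[C@@H]([C@H](O)COCc2ccc(OC)cc2)[C@H](C#C[Si](C)(C)C)[C@@H](C(C)C)CC1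
F8 | step 2 | C1 4-nitrobenzoate with inverted (required) C1 configuration | C=C1[C@@H]([C@@H](OC(=O)c2ccc(cc2)[N+](=O)[O-])COCc2ccc(OC)cc2)[C@H](C#C[Si](C)(C)C)[C@@H](C(C)C)CC1
F9 | step 2 | C7-methylidene alcohol with the required C1 configuration | C=C1[C@@H]([C@@H](O)COCc2ccc(OC)cc2)[C@H](C#C[Si](C)(C)C)[C@@H](C(C)C)CC1
F10 | step 5 | kinetic trimethylsilyl enol ether (C6=C7) of 11 | C[Si](C)(C)OC=1[C@@H]([C@@H](O[Si](C)(C)C(C)(C)C)COCc2ccc(OC)cc2)[C@H](C#C[Si](C)(C)C)[C@@H](C(C)C)CC=1
F11 | step 5 | C6 α-hydroxy ketone (C6–O trans to the C7a arm) | O=C1[C@@H]([C@@H](O[Si](C)(C)C(C)(C)C)COCc2ccc(OC)cc2)[C@H](C#C[Si](C)(C)C)[C@@H](C(C)C)C[C@@H]1O
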